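Remark (assumption): Kanzonol V has no stereocentre, no stereogenic double bond and no hindered axis. It is achiral, so "single enantiomer" is met by the constitution alone and no stereocontrol is planned.

Numbering used throughout:
- 1 2,4-dihydroxyacetophenone; 2 its 4-O-TIPS ether; 3 3-chloro-3-methylbut-1-yne; 4 propargyl ether
- 5, 6, 7 transient intermediates of the chromene-forming cascade; 8 8-acetylchromene
- 9 3-bromo-4-iodophenol; 10 prenyl bromide; 11 sodium phenoxide of 9; 12 prenylated bromo-iodophenol; 13 its TIPS ether
- 14 transient α-aryl ketone; 15 bis-TIPS Kanzonol V; 16 Kanzonol V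

## Analysis of the target

Kanzonol V (16) is a 2-arylbenzofuran. The benzofuran (O1, C2, C3, C3a–C7a) carries OH at C6 and a prenyl group at C5, and its C2 is bonded to C8 of a 2,2-dimethyl-2H-chromen-5-ol, whose pyran oxygen sits on C8a next to the inter-ring bond and whose free OH is para to that bond. There is no stereocentre and the C2–C8 bond rotates freely, so the problem is one of constitution and regiochemistry only. Three placements must be right: prenyl at C5 and not C7, the pyran fused through the oxygen ortho to the inter-ring bond and not the para one, and the furan closed onto the correct carbon of ring A. The ortho-prenylphenol closes to a chroman under acid and reacts with electrophilic halogen and oxidants, the chromene double bond is acid-sensitive, both alkenes forbid hydrogenolysis, and the free phenols oxidise easily. Protecting groups must therefore leave with fluoride, and the bond-forming chemistry must be basic or neutral.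

The feature this route exploits is that O1, C2 and C3, together with chromene C8, are the enol form of an 8-acetyl group (C8–C2(–O1)=C3). Ring A then contributes only the adjacent carbons C3a and C7a. If O1 is counted with the B-ring half, ring A stops being a 1,3-dioxygenated ring whose two oxygens must be told apart; it becomes a mono-phenol whose single OH (C6) is para to C3a and ortho to the prenyl carbon C5. The structure thus invites one operation that forges C3–C3a and O1–C7a onto an ortho-dihalogenated prenylphenol, closing the furan while joining the two halves.

## Retrosynthetic reasoning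

**16 from 15.** Only the two O–Si bonds are cut. Both phenols are carried as triisopropylsilyl ethers, which survive strong base and heat and leave under buffered fluoride, conditions that touch neither the prenyl group nor the chromene.

**15 from 8 and 13 (key disconnection).** The furan is cut at C3–C3a and O1–C7a, not at the usual O1–C2. All three non-arene furan atoms then come from the acetyl group of 8, and ring A becomes the 1-bromo-2-iodoarene 13. Halogen identity encodes the regiochemistry: iodine, para to the silyloxy group, marks C3a and reacts first; bromine, para to the prenyl group, marks C7a and reacts second. The forward reaction must α-arylate the methyl ketone at C–I to give 14 and then O-arylate the enolate of 14 at C–Br. The gain is that no alkyne has to be installed on ring B and no pair of ring-A hydroxyls has to be differentiated.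

**13 from 12, and 12 from 9 and 10.** The O–Si bond and then the C5–CH2 bond are cut. Phenol 9 has one OH and two ortho positions, one open and one flanked by bromine, so ortho C-alkylation of phenoxide 11 with 10 should place the prenyl group where it is needed. The halogens are bought in place, not introduced next to an alkene.

**8 from 4.** The pyran ring is opened at C4–C4a and O–C2 back to an aryl 1,1-dimethylpropargyl ether. In 4 the acetyl-bearing carbon blocks one ortho position, so the sigmatropic shift can only go to the carbon between the two oxygens. This gives the angular chromene on the oxygen next to the acetyl group, which is the required regiochemistry. The cascade runs through 5, 6 and 7.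

**4 from 2 and 3, and 2 from 1.** Two O-functionalisations are cut. In 1 the hydroxyl ortho to the acetyl group is hydrogen-bonded, so silylation takes the para hydroxyl first and leaves the chelated one for the propargyl unit of 3. The same carbonyl that later becomes C2/O1 of the furan thus also sorts the two B-ring oxygens.

## Alternatives that were turned down

**Alternative 1:** the textbook cut at O1–C2 and C3–C3a. Sonogashira coupling of iodophenol A1 with chromenyl alkyne A2, followed by 5-endo-dig closure of the ortho-alkynylphenol, would give 16 directly. The chemistry is sound. It was turned down because A1 is a 1,3-diol whose two hydroxyls must be carried through protection, halogen–metal exchange prenylation and an acidic deprotection beside the prenyl group. A2 also needs a one-carbon homologation that the acetyl group of 8 makes unnecessary. The route is at least two steps longer and puts acid next to the ortho-prenylphenol.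

**Alternative 2:** cut the inter-ring bond C2–C8. Suzuki coupling of benzofuran-2-ylboronic acid A3 with 8-bromochromene A4 would give 15. It was turned down for three reasons:
- The furan ring of A3 still has to be built on a ring A that again needs its own oxygen differentiated, so the hard problem is only moved.
- 2-Benzofuranylboron compounds protodeboronate readily.
- A4 has no short access: the carbonyl-blocked series that makes 8 delivers carbon, not halogen, at C8, and electrophilic halogenation of the chromene would not select C8 over C6 or the alkene.

**Alternative 3:** install both C5 units last by a double sigmatropic cascade. Bis-ether A5 would be heated so that the 6-O-(1,1-dimethylallyl) group migrates to carbon and the 2'-O-propargyl group closes the chromene in one operation. It was turned down because the allyl ether on C6 has two ortho carbons. The bond fixation of a benzofuran, as in related 7-oxygenated coumarins, favours migration to C7 between the two oxygens, so the expected product is the C7-prenyl isomer A6 and not the skeleton of 16. A5 also demands three differentiated phenols on a preformed arylbenzofuran.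

Key step: step 6

## Route

Step 1
Reactants: 1 2,4-dihydroxyacetophenone
Product: 2 1-[2-hydroxy-4-(triisopropylsilyloxy)phenyl]ethan-1-one
Conditions: TIPSCl (1.05 equiv), imidazole (2.2 equiv), CH2Cl2, 0 °C to rt
Reagents that add atoms: chlorotri(propan-2-yl)silane (TIPSCl), CC(C)[Si](Cl)(C(C)C)C(C)C
Why: Chemoselective O-silylation; the 2-OH is locked in a hydrogen bond to the acetyl carbonyl and is much less nucleophilic, so the bulky silyl chloride should take only the free 4-OH.

Step 2
Reactants: 2 1-[2-hydroxy-4-(triisopropylsilyloxy)phenyl]ethan-1-one; 3 3-chloro-3-methylbut-1-yne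
Product: 4 1-[2-(2-methylbut-3-yn-2-yloxy)-4-(triisopropylsilyloxy)phenyl]ethan-1-one
Conditions: 3 (1.5 equiv), DBU (1.6 equiv), CuCl2·2H2O (1 mol%), MeCN, 0 °C to rt
Reagents that add atoms: none
Why: Copper-catalysed propargylic etherification, in which a copper acetylide ionises the tertiary chloride and the phenoxide captures the propargylic cation equivalent; this tolerates hindered and chelated phenols, and the acetyl group and silyl ether are inert to DBU at this temperature.

Step 3
Reactants: 4 1-[2-(2-methylbut-3-yn-2-yloxy)-4-(triisopropylsilyloxy)phenyl]ethan-1-one
Product: 8 1-[2,2-dimethyl-5-(triisopropylsilyloxy)-2H-chromen-8-yl]ethan-1-one, via allenyl dienone 5 (not isolated), via allenyl phenol 6 (not isolated), via ortho-quinone methide 7 (not isolated)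
Conditions: o-xylene, 140 °C, sealed tube
Reagents that add atoms: none
Why: Aromatic propargyl Claisen rearrangement, tautomerisation, 1,5-hydrogen shift and oxa-6π electrocyclisation; the acetyl-bearing carbon blocks one ortho position, so the [3,3] shift can only reach the carbon between the two oxygens and the angular pyran on the former 2-oxygen is the only chromene that can form (5 is racemic and its stereocentre is lost on tautomerisation).

Step 4
Reactants: 9 3-bromo-4-iodophenol; 10 1-bromo-3-methylbut-2-ene (prenyl bromide)
Product: 12 5-bromo-4-iodo-2-(3-methylbut-2-en-1-yl)phenol, via sodium phenoxide 11 (not isolated)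
Conditions: NaH (1.05 equiv), toluene, 0 °C to rt; then 10 (1.1 equiv), rt to 50 °C
Reagents that add atoms: none
Why: Ortho C-alkylation of a sodium phenoxide as a tight ion pair in a non-polar solvent, with SN2 attack at the primary carbon of 10 giving the linear prenyl group; of the two ortho carbons, the one flanked by bromine is hindered and inductively deactivated, so the open one (the future C5) should react.

Step 5
Reactants: 12 5-bromo-4-iodo-2-(3-methylbut-2-en-1-yl)phenol
Product: 13 [5-bromo-4-iodo-2-(3-methylbut-2-en-1-yl)phenoxy]tri(propan-2-yl)silane
Conditions: TIPSCl (1.2 equiv), imidazole (2.5 equiv), DMF, rt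
Reagents that add atoms: chlorotri(propan-2-yl)silane (TIPSCl), CC(C)[Si](Cl)(C(C)C)C(C)C
Why: Standard phenol silylation; it removes the acidic proton before the enolate chemistry and matches the protecting group of 8, so one fluoride treatment ends the synthesis.

Step 6
Reactants: 8 1-[2,2-dimethyl-5-(triisopropylsilyloxy)-2H-chromen-8-yl]ethan-1-one; 13 [5-bromo-4-iodo-2-(3-methylbut-2-en-1-yl)phenoxy]tri(propan-2-yl)silane
Product: 15 2-[2,2-dimethyl-5-(triisopropylsilyloxy)-2H-chromen-8-yl]-5-(3-methylbut-2-en-1-yl)-6-(triisopropylsilyloxy)-1-benzofuran, via alpha-aryl ketone 14 (not isolated)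
Conditions: 8 (1.2 equiv), 13 (1.0 equiv), Pd2(dba)3 (2.5 mol%), Xantphos (6 mol%), NaOtBu (2.5 equiv), toluene, 80 °C then 110 °C
Reagents that add atoms: none
Why: Pd(0) should insert into the C–I bond of 13 well before the neighbouring C–Br bond, and the sodium enolate of 8 then displaces iodide on palladium and C–C reductive elimination gives 14 (palladium-catalysed ketone α-arylation, forming C3–C3a). Ketone 14 is more acidic than 8 and is deprotonated at once; at the higher temperature Pd(0) inserts into its C–Br bond, the enolate oxygen (Z-enolate, equilibrating through the ketone) binds palladium to form a six-membered oxapalladacycle, and C–O reductive elimination forms O1–C7a. The closest known reaction type is the domino C-arylation/O-arylation of ketones with ortho-dihaloarenes to benzofurans, the second half being the intramolecular O-arylation of enolates of α-(2-haloaryl) ketones. The furan is the only ring closed, by intramolecular C(sp2)–O coupling in a five-membered closure onto the aryl carbon, and it is born aromatic because the enol double bond is C2=C3. No stereocentre is formed. The step needs iodine-before-bromine site selectivity, which halogen identity secures although iodine is para to the donor oxygen. It needs mono- and not double C-arylation of the methyl group, which the ortho-bromo substituent of 14, the slight excess of 8 and the fast ring closure on heating should secure. O- over C-closure is assured because C-closure would give a four-membered ring. The trisubstituted prenyl alkene and the hindered chromene alkene are poor Heck acceptors, and the bulky silyl ethers should withstand tert-butoxide in toluene.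

Step 7
Reactants: 15 2-[2,2-dimethyl-5-(triisopropylsilyloxy)-2H-chromen-8-yl]-5-(3-methylbut-2-en-1-yl)-6-(triisopropylsilyloxy)-1-benzofuran
Product: 16 Kanzonol V (8-[6-hydroxy-5-(3-methylbut-2-en-1-yl)-1-benzofuran-2-yl]-2,2-dimethyl-2H-chromen-5-ol)
Conditions: TBAF (2.4 equiv), AcOH (2.4 equiv), THF, 0 °C
Reagents that add atoms: none
Why: Fluoride cleaves both aryl silyl ethers through Si–F bond formation; the acetic acid buffer keeps the electron-rich bis-phenol from standing as an air-sensitive phenoxide, and these near-neutral conditions leave the prenyl group and the chromene untouched.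

## Compound list

1 | 2,4-dihydroxyacetophenone | CC(=O)c1ccc(O)cc1O | starting material
2 | 1-[2-hydroxy-4-(triisopropylsilyloxy)phenyl]ethan-1-one | CC(=O)c1ccc(O[Si](C(C)C)(C(C)C)C(C)C)cc1O | intermediate
3 | 3-chloro-3-methylbut-1-yne | CC(C)(Cl)C#C | starting material
4 | 1-[2-(2-methylbut-3-yn-2-yloxy)-4-(triisopropylsilyloxy)phenyl]ethan-1-one | CC(=O)c1ccc(O[Si](C(C)C)(C(C)C)C(C)C)cc1OC(C)(C)C#C | intermediate
5 | 2-acetyl-6-(3-methylbuta-1,2-dien-1-yl)-5-(triisopropylsilyloxy)cyclohexa-2,4-dien-1-one (racemic, transient) | CC(=O)C1=CC=C(O[Si](C(C)C)(C(C)C)C(C)C)C(C=C=C(C)C)C1=O | intermediate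
6 | 1-[2-hydroxy-3-(3-methylbuta-1,2-dien-1-yl)-4-(triisopropylsilyloxy)phenyl]ethan-1-one | CC(=O)c1ccc(O[Si](C(C)C)(C(C)C)C(C)C)c(C=C=C(C)C)c1O | intermediate
7 | (6Z)-2-acetyl-6-(3-methylbut-2-en-1-ylidene)-5-(triisopropylsilyloxy)cyclohexa-2,4-dien-1-one | CC(=O)C1=CC=C(O[Si](C(C)C)(C(C)C)C(C)C)/C(=C/C=C(C)C)C1=O | intermediate
8 | 1-[2,2-dimethyl-5-(triisopropylsilyloxy)-2H-chromen-8-yl]ethan-1-one | CC(=O)c1ccc(O[Si](C(C)C)(C(C)C)C(C)C)c2C=CC(C)(C)Oc12 | intermediate
9 | 3-bromo-4-iodophenol | Oc1ccc(I)c(Br)c1 | starting material
10 | 1-bromo-3-methylbut-2-ene (prenyl bromide) | CC(C)=CCBr | starting material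
11 | sodium 3-bromo-4-iodophenoxide | [Na+].[O-]c1ccc(I)c(Br)c1 | intermediate
12 | 5-bromo-4-iodo-2-(3-methylbut-2-en-1-yl)phenol | CC(C)=CCc1cc(I)c(Br)cc1O | intermediate
13 | [5-bromo-4-iodo-2-(3-methylbut-2-en-1-yl)phenoxy]tri(propan-2-yl)silane | CC(C)=CCc1cc(I)c(Br)cc1O[Si](C(C)C)(C(C)C)C(C)C | intermediate
14 | 2-[2-bromo-5-(3-methylbut-2-en-1-yl)-4-(triisopropylsilyloxy)phenyl]-1-[2,2-dimethyl-5-(triisopropylsilyloxy)-2H-chromen-8-yl]ethan-1-one | CC(C)=CCc1cc(CC(=O)c2ccc(O[Si](C(C)C)(C(C)C)C(C)C)c3C=CC(C)(C)Oc23)c(Br)cc1O[Si](C(C)C)(C(C)C)C(C)C | intermediate
15 | 2-[2,2-dimethyl-5-(triisopropylsilyloxy)-2H-chromen-8-yl]-5-(3-methylbut-2-en-1-yl)-6-(triisopropylsilyloxy)-1-benzofuran | CC(C)=CCc1cc2cc(-c3ccc(O[Si](C(C)C)(C(C)C)C(C)C)c4c3OC(C)(C)C=C4)oc2cc1O[Si](C(C)C)(C(C)C)C(C)C | intermediate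
16 | Kanzonol V | CC(C)=CCc1cc2cc(-c3ccc(O)c4c3OC(C)(C)C=C4)oc2cc1O | target

## Step count and risk

Total step count: 7. Longest linear sequence: 5 (steps 1, 2, 3, 6, 7). The A-ring branch (steps 4 and 5) joins at step 6.

Least certain steps:

**Step 6 (key step).** Most likely to go wrong is a second intermolecular C-arylation of the enolate of 14 before the ring closes, because the C–I bond of unreacted 13 is more reactive than the C–Br bond that must be engaged for closure. Further risks are early insertion into C–Br, hydrodehalogenation, and base-induced loss of the B-ring silyl group, which would give a phenoxide para to the acetyl group and shut down enolisation. The fallback changes the approach to an alkyne route in which hydroxide supplies the furan oxygen; it sets out from 8 and 13 and comes back at 16. Ketone 8 would be converted with LDA and diethyl chlorophosphate into the enol phosphate F1 and, without isolation, with further LDA into the terminal alkyne F2. Sonogashira coupling of F2 with 13 at the C–I bond (PdCl2(PPh3)2, CuI, Et3N, rt) would give the bromo-tolane F3. Palladium-catalysed hydroxylation of its C–Br bond (Pd2(dba)3, t-BuXPhos, KOH, dioxane–water, 100 °C) would be followed in the same flask by 5-endo-dig attack of the new phenoxide on the alkyne. Hydroxide at this temperature should also strip both silyl ethers; a final TBAF/AcOH treatment of the crude material would complete this, giving 16.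

**Step 4.** O-alkylation competing with C-alkylation, a second prenylation, and some attack at the hindered ortho position may erode the yield, since the halogenated phenoxide is a weak carbon nucleophile. The fallback sets out from 9 and comes back at 12. O-allylation (allyl bromide, K2CO3, acetone) would give the allyl ether F4. Aromatic Claisen rearrangement (PhNEt2, 190 °C) would give the ortho-allylphenol F5, with chromatographic removal of any isomer from migration toward bromine. Cross-metathesis of F5 with 2-methylbut-2-ene (second-generation ruthenium benzylidene catalyst, CH2Cl2, 40 °C) would convert allyl into prenyl and give 12.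

**Step 2.** Etherification of the chelated, hindered phenoxide may be slow, and elimination of the tertiary chloride to the enyne may outrun it. The fallback sets out from 2 and comes back at 8, replacing steps 2 and 3 together. Direct chromenylation of 2 with 3-methylbut-2-enal (PhB(OH)2, propionic acid, toluene, reflux with water removal) would proceed by ortho-hydroxyalkylation through the aryl boronate, dehydration to the ortho-quinone methide and oxa-6π closure. The acetyl-blocked ring leaves only the carbon between the oxygens for attack, so the same chromene 8 would result without a new isolated compound.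

**Step 3.** The [3,3] shift must reach a carbon flanked by the bulky silyloxy group; steric retardation could force prolonged heating, with ether cleavage and decomposition. The fallback sets out from 4 and comes back at 8. Semi-hydrogenation of the alkyne (Pd/CaCO3–Pb, quinoline, H2) would give the 1,1-dimethylallyl ether F6. Aromatic Claisen rearrangement at lower temperature (PhNEt2, 130–150 °C) would deliver the ortho-prenylphenol F7, again with only one ortho carbon available. Dehydrogenative cyclisation with DDQ (benzene, 80 °C), by hydride abstraction to the ortho-quinone methide and oxa-6π closure, would give 8; no other prenyl group is present at this stage.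

Further compounds

F1 | step 6 | diethyl 1-[2,2-dimethyl-5-(triisopropylsilyloxy)-2H-chromen-8-yl]ethenyl phosphate | C=C(OP(=O)(OCC)OCC)c1ccc(O[Si](C(C)C)(C(C)C)C(C)C)c2C=CC(C)(C)Oc12
F2 | step 6 | [(8-ethynyl-2,2-dimethyl-2H-chromen-5-yl)oxy]tri(propan-2-yl)silane | C#Cc1ccc(O[Si](C(C)C)(C(C)C)C(C)C)c2C=CC(C)(C)Oc12
F3 | step 6 | 8-{[2-bromo-5-(3-methylbut-2-en-1-yl)-4-(triisopropylsilyloxy)phenyl]ethynyl}-2,2-dimethyl-5-(triisopropylsilyloxy)-2H-chromene | CC(C)=CCc1cc(C#Cc2ccc(O[Si](C(C)C)(C(C)C)C(C)C)c3C=CC(C)(C)Oc23)c(Br)cc1O[Si](C(C)C)(C(C)C)C(C)C
F4 | step 4 | 2-bromo-1-iodo-4-(prop-2-en-1-yloxy)benzene | C=CCOc1ccc(I)c(Br)c1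
F5 | step 4 | 5-bromo-4-iodo-2-(prop-2-en-1-yl)phenol | C=CCc1cc(I)c(Br)cc1O
F0 | step 2 | none | none
F6 | step 3 | 1-[2-(2-methylbut-3-en-2-yloxy)-4-(triisopropylsilyloxy)phenyl]ethan-1-one | CC(=O)c1ccc(O[Si](C(C)C)(C(C)C)C(C)C)cc1OC(C)(C)C=C
F7 | step 3 | 1-[2-hydroxy-3-(3-methylbut-2-en-1-yl)-4-(triisopropylsilyloxy)phenyl]ethan-1-one | CC(=O)c1ccc(O[Si](C(C)C)(C(C)C)C(C)C)c(CC=C(C)C)c1O
A1 | alternative 1 | 4-iodo-6-(3-methylbut-2-en-1-yl)benzene-1,3-diol | CC(C)=CCc1cc(I)c(O)cc1O
A2 | alternative 1 | 8-ethynyl-2,2-dimethyl-2H-chromen-5-ol | C#Cc1ccc(O)c2C=CC(C)(C)Oc12
A3 | alternative 2 | [5-(3-methylbut-2-en-1-yl)-6-(triisopropylsilyloxy)-1-benzofuran-2-yl]boronic acid | CC(C)=CCc1cc2cc(B(O)O)oc2cc1O[Si](C(C)C)(C(C)C)C(C)C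
A4 | alternative 2 | [(8-bromo-2,2-dimethyl-2H-chromen-5-yl)oxy]tri(propan-2-yl)silane | Brc1ccc(O[Si](C(C)C)(C(C)C)C(C)C)c2C=CC(C)(C)Oc12
A5 | alternative 3 | 6-(2-methylbut-3-en-2-yloxy)-2-[2-(2-methylbut-3-yn-2-yloxy)-4-(triisopropylsilyloxy)phenyl]-1-benzofuran | C=CC(C)(C)Oc1ccc2cc(-c3ccc(O[Si](C(C)C)(C(C)C)C(C)C)cc3OC(C)(C)C#C)oc2c1
A6 | alternative 3 | 2-[2,2-dimethyl-5-(triisopropylsilyloxy)-2H-chromen-8-yl]-7-(3-methylbut-2-en-1-yl)-1-benzofuran-6-ol | CC(C)=CCc1c(O)ccc2cc(-c3ccc(O[Si](C(C)C)(C(C)C)C(C)C)c4c3OC(C)(C)C=C4)oc12
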